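The route grows flavanone ring A on C8'' of benzylated apigenin, so the crowded C8–C8'' bond is never made by coupling. Ring A has its aryl-bearing C8 between the oxygenated C8a and C7, with the C5 oxygen para to it. That is the pattern delivered when a vinylketene from a 3-alkoxycyclobutenone meets an aryl ynol ether. In one thermal operation the flavon-8-yl triisopropylsilyl ynol ether and 3-(benzyloxy)cyclobutenone form C8–C8a, C6–C7 and C4a–C8a and the benzene ring. Desilylation then leaves ring A locally symmetric, so C-acetylation needs no regiocontrol. Chromone formation and a catalyst-controlled aryl addition set C2, and one hydrogenolysis ends the route.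

Key step: step 6

Remark: the target formula fixes only C2; the C8–C8'' axis between four ortho oxygens is left open, so the route aims at the (2S) compound whatever the axis, and atropisomers, should they not interconvert, are carried together from compound 18 on.

Step 1
Reactants: 1 apigenin
Product: 2 5,7,4'-tri-O-benzylapigenin
Conditions: BnBr (4 equiv), K2CO3, Bu4NI (cat.), DMF, 80 °C
Reagents that add atoms: benzyl bromide, BrCc1ccccc1
Why: Williamson ether synthesis, with excess bromide and heat chosen so that the chelated 5-OH is alkylated along with the 7- and 4'-OH.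

Step 2
Reactants: 2 5,7,4'-tri-O-benzylapigenin
Product: 3 8-iodo-5,7,4'-tri-O-benzylapigenin
Conditions: I2, AgOCOCF3, CH2Cl2, 0 °C → rt, dark
Reagents that add atoms: iodine, II
Why: Electrophilic aromatic iodination with silver-activated iodine, expected at C8 because in a 5,7-dialkoxyflavone this position between O1 and the C7 ether is the most reactive, whereas C6 is flanked by two benzyloxy groups and C3 belongs to the electron-poor pyranone.

Step 3
Reactants: 3 8-iodo-5,7,4'-tri-O-benzylapigenin; 4 trimethylsilylacetylene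
Product: 6 8-ethynyl-5,7,4'-tri-O-benzylapigenin, via trimethylsilylalkyne 5 (not isolated)
Conditions: PdCl2(PPh3)2 (5 mol%), CuI (10 mol%), Et3N, THF, 60 °C, Ar; then K2CO3, MeOH, rt
Reagents that add atoms: none
Why: Sonogashira coupling of the aryl iodide with the slim silylalkyne, then base-catalysed methanolysis of the alkynyl C–Si bond in the same flask under argon, which should leave the flavone and the benzyl ethers untouched.

Step 4
Reactants: 6 8-ethynyl-5,7,4'-tri-O-benzylapigenin
Product: 9 8-{[(triisopropylsilyl)oxy]ethynyl}-5,7,4'-tri-O-benzylapigenin, via lithium acetylide 7 (not isolated), via lithium ynolate 8 (not isolated)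
Conditions: LiN(SiMe3)2, THF, −78 °C; t-BuOOLi (from t-BuOOH and LiN(SiMe3)2), −78 → 0 °C; i-Pr3SiOTf, −78 → 0 °C
Reagents that add atoms: tert-butyl hydroperoxide, CC(C)(C)OO; triisopropylsilyl trifluoromethanesulfonate, CC(C)[Si](OS(=O)(=O)C(F)(F)F)(C(C)C)C(C)C
Why: Electrophilic oxygenation of a lithium acetylide by t-BuOOLi (ynolate formation) followed by O-silylation with the bulky silyl triflate is a standard entry to silyl ynol ethers; the amide base removes only the alkyne proton, and the pyranone, a doubly donor-substituted vinylogous ester, is expected to resist the peroxide at low temperature.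

Step 5
Reactants: 10 3-ethoxycyclobut-2-en-1-one
Product: 11 3-(benzyloxy)cyclobut-2-en-1-one
Conditions: BnOH (3 equiv), camphorsulfonic acid (5 mol%), PhMe, 40 °C, reduced pressure (−EtOH)
Reagents that add atoms: benzyl alcohol, OCc1ccccc1
Why: Acid-catalysed transetherification of a vinylogous ester by addition–elimination at C3, driven to the benzyl ether by stripping off ethanol.

Step 6
Reactants: 9 8-{[(triisopropylsilyl)oxy]ethynyl}-5,7,4'-tri-O-benzylapigenin; 11 3-(benzyloxy)cyclobut-2-en-1-one
Product: 16 8-{4-(benzyloxy)-2-hydroxy-6-[(triisopropylsilyl)oxy]phenyl}-5,7,4'-tri-O-benzylapigenin, via vinylketene 12 (not isolated), via vinylcyclobutenone 13 (not isolated), via dienylketene 14 (not isolated), via cyclohexadienone 15 (not isolated)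
Conditions: 11 (1.5 equiv), PhMe, 110 °C, sealed tube, Ar
Reagents that add atoms: none
Why: Heat opens 11 by four-electron electrocyclic ring opening to vinylketene 12, whose central carbon is attacked by the aryl-bearing, nucleophilic carbon of the ynol ether in a [2+2] cycloaddition that gives vinylcyclobutenone 13 (bonds C8–C8a and C6–C7), and 13 opens in the same way to the 3,4-cis dienylketene 14. Ring A then closes by six-electron electrocyclisation of 14 between the ketene carbon and the terminal methylene (bond C4a–C8a), and dienone 15 tautomerises to phenol 16. The closest known reaction is the Danheiser benzannulation of cyclobutenones with silyl ynol ethers, here with a 3-alkoxy substituent on the four-membered ring. No stereocentre is created, since the sp3 carbon of 13 is lost on ring opening and the new biaryl axis forms without bias. The selectivity needed is regiochemical and rests on ketene polarity together with the oxygen-polarised alkyne, which puts the flavonyl group between the new hydroxyl and the silyl ether with the benzyl ether para to it, while chemoselectivity follows from the ynol ether being far more reactive towards ketenes than the pyranone C=C or C=O. Strain release in both ring openings and aromatisation drive the cascade under neutral conditions, and because the hindered aryl group arrives on a linear alkyne its two ortho substituents should not block bond formation.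

Step 7
Reactants: 16 8-{4-(benzyloxy)-2-hydroxy-6-[(triisopropylsilyl)oxy]phenyl}-5,7,4'-tri-O-benzylapigenin
Product: 17 8-[4-(benzyloxy)-2,6-dihydroxyphenyl]-5,7,4'-tri-O-benzylapigenin
Conditions: Bu4NF, THF, 0 °C; aq. NH4Cl
Reagents that add atoms: none
Why: Fluoride-induced cleavage of the aryl silyl ether, which spares benzyl ethers and the flavone and turns ring A into a 2-aryl-5-benzyloxyresorcinol whose two free positions C4a and C6 are equivalent.

Step 8
Reactants: 17 8-[4-(benzyloxy)-2,6-dihydroxyphenyl]-5,7,4'-tri-O-benzylapigenin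
Product: 18 8-[3-acetyl-4-(benzyloxy)-2,6-dihydroxyphenyl]-5,7,4'-tri-O-benzylapigenin
Conditions: Ac2O (1.05 equiv), BF3·OEt2, EtOAc, 0 °C → rt; aq. NaHCO3
Reagents that add atoms: acetic anhydride, CC(=O)OC(C)=O
Why: Friedel–Crafts C-acetylation of the phloroglucinol-type ring, by far the most nucleophilic arene present, at or below room temperature where aryl benzyl ethers tolerate BF3; because C4a and C6 are equivalent only one monoketone can form, and the acetyl group deactivates the ring against a second acylation.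

Step 9
Reactants: 18 8-[3-acetyl-4-(benzyloxy)-2,6-dihydroxyphenyl]-5,7,4'-tri-O-benzylapigenin
Product: 19 8-[3-acetyl-4,6-bis(benzyloxy)-2-hydroxyphenyl]-5,7,4'-tri-O-benzylapigenin
Conditions: BnBr (1.1 equiv), K2CO3, acetone, rt → 50 °C
Reagents that add atoms: benzyl bromide, BrCc1ccccc1
Why: Williamson ether synthesis selective for the C7 hydroxyl, which lies para to the acetyl group and is the more acidic, while the C8a hydroxyl is held in a hydrogen bond to the ketone and stays free for ring closure.

Step 10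
Reactants: 19 8-[3-acetyl-4,6-bis(benzyloxy)-2-hydroxyphenyl]-5,7,4'-tri-O-benzylapigenin
Product: 21 5,7-bis(benzyloxy)-8-(5,7,4'-tri-O-benzylapigenin-8-yl)-4H-chromen-4-one, via enaminone 20 (not isolated)
Conditions: Me2NCH(OMe)2, PhMe, 95 °C; then 2 M aq. HCl, CH2Cl2, rt
Reagents that add atoms: N,N-dimethylformamide dimethyl acetal, COC(OC)N(C)C
Why: Condensation of the methyl ketone with the amide acetal gives the enaminone, and acid then triggers intramolecular addition–elimination by the C8a hydroxyl with loss of dimethylamine, the standard enaminone route to chromones, under conditions mild enough for the benzyl ethers.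

Step 11
Reactants: 21 5,7-bis(benzyloxy)-8-(5,7,4'-tri-O-benzylapigenin-8-yl)-4H-chromen-4-one; 22 4-(benzyloxy)phenylboronic acid
Product: 23 (2S)-5,7-bis(benzyloxy)-2-[4-(benzyloxy)phenyl]-8-(5,7,4'-tri-O-benzylapigenin-8-yl)-2,3-dihydro-4H-chromen-4-one
Conditions: 22 (3 equiv), Pd(OCOCF3)2 (10 mol%), (R)-4-tert-butyl-2-(pyridin-2-yl)-4,5-dihydrooxazole (12 mol%), NH4PF6 (30 mol%), H2O (5 equiv), ClCH2CH2Cl, 60 °C
Reagents that add atoms: none
Why: Palladium-catalysed asymmetric conjugate addition of an arylboronic acid to a chromone (transmetalation, face-selective carbopalladation of C2–C3, protonolysis of the palladium enolate), in which the pyridine–oxazoline ligand controls the face; the (R)-ligand is chosen because the facial model of this catalyst, the mirror image of the one by which the (S)-ligand gives (R)-adducts of cyclic enones, is expected to place the aryl group on the Re face of C2 and so give the 2S centre, while the mildly acidic medium protects the product from ring opening and the fully substituted C2'' of the flavone is no acceptor.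

Step 12
Reactants: 23 (2S)-5,7-bis(benzyloxy)-2-[4-(benzyloxy)phenyl]-8-(5,7,4'-tri-O-benzylapigenin-8-yl)-2,3-dihydro-4H-chromen-4-one
Product: 24 (2S)-5,7-dihydroxy-2-(4-hydroxyphenyl)-8-[5,7-dihydroxy-2-(4-hydroxyphenyl)-4-oxo-4H-chromen-8-yl]-2,3-dihydro-4H-chromen-4-one
Conditions: H2 (1 atm), 10% Pd/C, THF/MeOH, rt
Reagents that add atoms: none
Why: Catalytic hydrogenolysis of the six aryl benzyl ethers under neutral conditions, which offers no base to open the flavanone ring and epimerise C2 and is stopped once the ethers are cleaved so that the flavone C2''=C3'' bond and both ketones are kept.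

Compound list

1 | apigenin, 5,7-dihydroxy-2-(4-hydroxyphenyl)-4H-chromen-4-one | O=c1cc(-c2ccc(O)cc2)oc2cc(O)cc(O)c12 | starting material
2 | 5,7,4'-tri-O-benzylapigenin, 5,7-bis(benzyloxy)-2-[4-(benzyloxy)phenyl]-4H-chromen-4-one | O=c1cc(-c2ccc(OCc3ccccc3)cc2)oc2cc(OCc3ccccc3)cc(OCc3ccccc3)c12 | intermediate
3 | 8-iodo-5,7,4'-tri-O-benzylapigenin | O=c1cc(-c2ccc(OCc3ccccc3)cc2)oc2c(I)c(OCc3ccccc3)cc(OCc3ccccc3)c12 | intermediate
4 | trimethylsilylacetylene | C#C[Si](C)(C)C | starting material
5 | 8-[(trimethylsilyl)ethynyl]-5,7,4'-tri-O-benzylapigenin | O=c1cc(-c2ccc(OCc3ccccc3)cc2)oc2c(C#C[Si](C)(C)C)c(OCc3ccccc3)cc(OCc3ccccc3)c12 | intermediate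
6 | 8-ethynyl-5,7,4'-tri-O-benzylapigenin | O=c1cc(-c2ccc(OCc3ccccc3)cc2)oc2c(C#C)c(OCc3ccccc3)cc(OCc3ccccc3)c12 | intermediate
7 | lithium acetylide of 6, [2-(5,7,4'-tri-O-benzylapigenin-8-yl)ethynyl]lithium | O=c1cc(-c2ccc(OCc3ccccc3)cc2)oc2c(C#C[Li])c(OCc3ccccc3)cc(OCc3ccccc3)c12 | intermediate
8 | lithium ynolate, lithium 2-(5,7,4'-tri-O-benzylapigenin-8-yl)ethynolate | O=c1cc(-c2ccc(OCc3ccccc3)cc2)oc2c(C#CO[Li])c(OCc3ccccc3)cc(OCc3ccccc3)c12 | intermediate
9 | 8-{[(triisopropylsilyl)oxy]ethynyl}-5,7,4'-tri-O-benzylapigenin | O=c1cc(-c2ccc(OCc3ccccc3)cc2)oc2c(C#CO[Si](C(C)C)(C(C)C)C(C)C)c(OCc3ccccc3)cc(OCc3ccccc3)c12 | intermediate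
10 | 3-ethoxycyclobut-2-en-1-one | CCOC1=CC(=O)C1 | starting material
11 | 3-(benzyloxy)cyclobut-2-en-1-one | O=C1C=C(OCc2ccccc2)C1 | intermediate
12 | vinylketene, 3-(benzyloxy)buta-1,3-dien-1-one | O=C=CC(=C)OCc1ccccc1 | intermediate
13 | vinylcyclobutenone, 4-[1-(benzyloxy)ethenyl]-2-(5,7,4'-tri-O-benzylapigenin-8-yl)-3-[(triisopropylsilyl)oxy]cyclobut-2-en-1-one, racemic at C4 | O=C1C(c2c(OCc3ccccc3)cc(OCc3ccccc3)c3c(=O)cc(-c4ccc(OCc5ccccc5)cc4)oc23)=C(O[Si](C(C)C)(C(C)C)C(C)C)C1C(=C)OCc1ccccc1 | intermediate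
14 | dienylketene, (3E)-5-(benzyloxy)-2-(5,7,4'-tri-O-benzylapigenin-8-yl)-3-[(triisopropylsilyl)oxy]hexa-1,3,5-trien-1-one | O=C=C(c1c(OCc2ccccc2)cc(OCc2ccccc2)c2c(=O)cc(-c3ccc(OCc4ccccc4)cc3)oc12)/C(O[Si](C(C)C)(C(C)C)C(C)C)=C\C(=C)OCc1ccccc1 | intermediate
15 | cyclohexadienone, 5-(benzyloxy)-2-(5,7,4'-tri-O-benzylapigenin-8-yl)-3-[(triisopropylsilyl)oxy]cyclohexa-2,4-dien-1-one | O=C1CC(OCc2ccccc2)=CC(O[Si](C(C)C)(C(C)C)C(C)C)=C1c1c(OCc2ccccc2)cc(OCc2ccccc2)c2c(=O)cc(-c3ccc(OCc4ccccc4)cc3)oc12 | intermediate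
16 | 8-{4-(benzyloxy)-2-hydroxy-6-[(triisopropylsilyl)oxy]phenyl}-5,7,4'-tri-O-benzylapigenin | Oc1cc(OCc2ccccc2)cc(O[Si](C(C)C)(C(C)C)C(C)C)c1-c1c(OCc2ccccc2)cc(OCc2ccccc2)c2c(=O)cc(-c3ccc(OCc4ccccc4)cc3)oc12 | intermediate
17 | 8-[4-(benzyloxy)-2,6-dihydroxyphenyl]-5,7,4'-tri-O-benzylapigenin | Oc1cc(OCc2ccccc2)cc(O)c1-c1c(OCc2ccccc2)cc(OCc2ccccc2)c2c(=O)cc(-c3ccc(OCc4ccccc4)cc3)oc12 | intermediate
18 | 8-[3-acetyl-4-(benzyloxy)-2,6-dihydroxyphenyl]-5,7,4'-tri-O-benzylapigenin | CC(=O)c1c(OCc2ccccc2)cc(O)c(-c2c(OCc3ccccc3)cc(OCc3ccccc3)c3c(=O)cc(-c4ccc(OCc5ccccc5)cc4)oc23)c1O | intermediate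
19 | 8-[3-acetyl-4,6-bis(benzyloxy)-2-hydroxyphenyl]-5,7,4'-tri-O-benzylapigenin | CC(=O)c1c(OCc2ccccc2)cc(OCc2ccccc2)c(-c2c(OCc3ccccc3)cc(OCc3ccccc3)c3c(=O)cc(-c4ccc(OCc5ccccc5)cc4)oc23)c1O | intermediate
20 | enaminone, 8-{4,6-bis(benzyloxy)-3-[(2E)-3-(dimethylamino)prop-2-enoyl]-2-hydroxyphenyl}-5,7,4'-tri-O-benzylapigenin | CN(C)/C=C/C(=O)c1c(OCc2ccccc2)cc(OCc2ccccc2)c(-c2c(OCc3ccccc3)cc(OCc3ccccc3)c3c(=O)cc(-c4ccc(OCc5ccccc5)cc4)oc23)c1O | intermediate
21 | 5,7-bis(benzyloxy)-8-(5,7,4'-tri-O-benzylapigenin-8-yl)-4H-chromen-4-one | O=c1ccoc2c1c(OCc1ccccc1)cc(OCc1ccccc1)c2-c1c(OCc2ccccc2)cc(OCc2ccccc2)c2c(=O)cc(-c3ccc(OCc4ccccc4)cc3)oc12 | intermediate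
22 | 4-(benzyloxy)phenylboronic acid | OB(O)c1ccc(OCc2ccccc2)cc1 | starting material
23 | (2S)-5,7-bis(benzyloxy)-2-[4-(benzyloxy)phenyl]-8-(5,7,4'-tri-O-benzylapigenin-8-yl)-2,3-dihydro-4H-chromen-4-one | O=C1C[C@@H](c2ccc(OCc3ccccc3)cc2)Oc2c1c(OCc1ccccc1)cc(OCc1ccccc1)c2-c1c(OCc2ccccc2)cc(OCc2ccccc2)c2c(=O)cc(-c3ccc(OCc4ccccc4)cc3)oc12 | intermediate
24 | (2S)-5,7-dihydroxy-2-(4-hydroxyphenyl)-8-[5,7-dihydroxy-2-(4-hydroxyphenyl)-4-oxo-4H-chromen-8-yl]-2,3-dihydro-4H-chromen-4-one | O=C1C[C@@H](c2ccc(O)cc2)Oc2c1c(O)cc(O)c2-c1c(O)cc(O)c2c(=O)cc(-c3ccc(O)cc3)oc12 | target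

Total step count: 12. Longest linear sequence: 11 steps (steps 1 to 4 and 6 to 12, from apigenin); step 5 is a one-step side branch.

Steps most likely to fail

Step 6. The donor-stabilised cyclobutenone may open more slowly than the ynol ether decays thermally (loss of the silyl group, ketene formation). The vinylketene may also be used up by self-condensation or by acylating the product phenol before it meets the alkyne. The fallback keeps the annulation but makes the same vinylketene 12 without heat, by the known pairing of dehydrochlorination-derived vinylketenes with silyl ynol ethers. It sets out from 9. Commercial ethyl (E)-3-ethoxybut-2-enoate is exchanged with benzyl alcohol under acid catalysis to ethyl (E)-3-(benzyloxy)but-2-enoate F1. This is saponified with LiOH to (E)-3-(benzyloxy)but-2-enoic acid F2 and converted with (COCl)2 into (E)-3-(benzyloxy)but-2-enoyl chloride F3. Et3N added to F3 and 9 in CH2Cl2 at 0 °C to room temperature should give 12 by 1,4-elimination and, by [2+2] cycloaddition, vinylcyclobutenone 13. Warming 13 in toluene to 80 °C should take it through 14 and 15, and the route is rejoined at 16.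

Step 4. The peroxide anion or the ynolate may attack the pyranone (conjugate addition, ring opening), or silylation may go to carbon instead of oxygen. The fallback gives up the ynol ether and makes the C8–C8'' bond by cross-coupling. It sets out from 3. Miyaura borylation (bis(pinacolato)diboron, PdCl2(dppf), KOAc, dioxane, 90 °C) should give 8-(4,4,5,5-tetramethyl-1,3,2-dioxaborolan-2-yl)-5,7,4'-tri-O-benzylapigenin F4. Commercial 1-[2,4-bis(benzyloxy)-6-hydroxyphenyl]ethan-1-one is iodinated ortho to its hydroxyl with N-iodosuccinimide to give 1-[4,6-bis(benzyloxy)-2-hydroxy-3-iodophenyl]ethan-1-one F5. Suzuki–Miyaura coupling of F4 with F5 (Pd(OAc)2, SPhos, K3PO4, toluene/water, 100 °C) rejoins the route at 19. The price is a cross-coupling that has to form a biaryl with four ortho substituents.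

Step 11. Aryl transfer to the electron-rich, hindered chromone may be slower than protodeboronation and homocoupling of the boronic acid, and the neighbouring biaryl axis may erode facial control. The fallback closes the pyranone ring from oxygen instead of adding the aryl group to it. It sets out from 19. Claisen–Schmidt condensation with 4-(benzyloxy)benzaldehyde (KOH, EtOH/THF, rt) should give (E)-1-[4,6-bis(benzyloxy)-2-hydroxy-3-(5,7,4'-tri-O-benzylapigenin-8-yl)phenyl]-3-[4-(benzyloxy)phenyl]prop-2-en-1-one F6. F6 is then cyclised by enantioselective intramolecular oxa-Michael addition under a cinchona-derived bifunctional thiourea, using the pseudoenantiomer that leads to the 2S product. Enantiomeric enrichment by crystallisation or chiral chromatography follows if needed, and the route is rejoined at 23.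

Further compounds

F1 | step 6 | ethyl (E)-3-(benzyloxy)but-2-enoate | CCOC(=O)/C=C(\C)OCc1ccccc1
F2 | step 6 | (E)-3-(benzyloxy)but-2-enoic acid | OC(=O)/C=C(\C)OCc1ccccc1
F3 | step 6 | (E)-3-(benzyloxy)but-2-enoyl chloride | ClC(=O)/C=C(\C)OCc1ccccc1
F4 | step 4 | 8-(4,4,5,5-tetramethyl-1,3,2-dioxaborolan-2-yl)-5,7,4'-tri-O-benzylapigenin | O=c1cc(-c2ccc(OCc3ccccc3)cc2)oc2c(B3OC(C)(C)C(C)(C)O3)c(OCc3ccccc3)cc(OCc3ccccc3)c12
F5 | step 4 | 1-[4,6-bis(benzyloxy)-2-hydroxy-3-iodophenyl]ethan-1-one | CC(=O)c1c(OCc2ccccc2)cc(OCc2ccccc2)c(I)c1O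
F6 | step 11 | (E)-1-[4,6-bis(benzyloxy)-2-hydroxy-3-(5,7,4'-tri-O-benzylapigenin-8-yl)phenyl]-3-[4-(benzyloxy)phenyl]prop-2-en-1-one | O=C(/C=C/c1ccc(OCc2ccccc2)cc1)c1c(OCc2ccccc2)cc(OCc2ccccc2)c(-c2c(OCc3ccccc3)cc(OCc3ccccc3)c3c(=O)cc(-c4ccc(OCc5ccccc5)cc4)oc23)c1O
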